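**Plan**

- Retrosynthesis cuts, in order: the two ring-A prenyl groups back to C-allyl groups (cross-metathesis); the oxepine C–O bond between the ring-B 2'-oxygen and the CH that carries C(CH3)2OH, giving a 2'-phenoxide and an (S)-2,3-epoxy-3-methylbutyl group on C3; the epoxide back to a 3-prenyl group; the flavone back to a 2-prenyl-1,3-diketone made from an acetophenone, a benzoic acid and prenyl bromide.
- Enabling feature: O2' and the side-chain CH are held close by the rigid sp2 unit C2'–C1'–C2=C3 (ring B and pyranone ring C) plus the C3 methylene, so a 2'-phenoxide can open the epoxide at its secondary carbon and close the seven-membered ring D (7-exo-tet). This copies the presumed biosynthesis from a 3-prenyl-2'-hydroxyflavone.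
- Precursor design: all four phenols travel as allyl ethers and the ring-A side arms as C-allyl groups. Monosubstituted alkenes are nearly inert to the dioxirane that epoxidises the single trisubstituted (prenyl) alkene, and the O-allyl groups are removed in the key step itself.
- Forward order: ring A is dressed by a double Claisen rearrangement; the 1,3-diketone is assembled and C-prenylated; ring C closes by cyclodehydration; ring D closes by the deallylation/epoxide-opening cascade; the prenyl groups are completed last.
- Stereochemistry: the one stereocentre comes from catalyst-controlled epoxidation with the L-fructose-derived ketone, which should give the (S)-epoxide, and is transferred with inversion in the ring closure to give R.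

Key step: step 9

Remark: allyl = prop-2-en-1-yl and prenyl = 3-methylbut-2-en-1-yl, with flavone numbering (ring B primed); the L-fructose-derived ketone is taken as a purchasable catalyst, and species only partly converted when one transformation is repeated at like groups within a step are not numbered.

**Route**

Step 1
Reactants: 1 2,4,6-trihydroxyacetophenone; 2 allyl bromide
Product: 3 1-[2-hydroxy-4,6-bis(allyloxy)phenyl]ethanone
Conditions: allyl bromide (2.1 equiv), K2CO3 (2.2 equiv), acetone, reflux
Reagents that add atoms: allyl bromide, C=CCBr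
Why: Williamson etherification, in which the two phenols not locked in the hydrogen bond to the acetyl carbonyl should be alkylated first, leaving the chelated 2-OH free.

Step 2
Reactants: 3 1-[2-hydroxy-4,6-bis(allyloxy)phenyl]ethanone
Product: 4 1-(3,5-diallyl-2,4,6-trihydroxyphenyl)ethanone
Conditions: N,N-diethylaniline, 200 °C, argon
Reagents that add atoms: none
Why: Double aromatic Claisen rearrangement; each allyl ether has a free ortho carbon, and if C5 is filled first the remaining ether reaches C3 by the para-Claisen (Claisen–Cope) path, so every pathway should converge on the 3,5-diallyl triol.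

Step 3
Reactants: 4 1-(3,5-diallyl-2,4,6-trihydroxyphenyl)ethanone; 2 allyl bromide
Product: 5 1-[3,5-diallyl-2-hydroxy-4,6-bis(allyloxy)phenyl]ethanone
Conditions: allyl bromide (2.1 equiv), K2CO3 (2.2 equiv), acetone, 50 °C
Reagents that add atoms: allyl bromide, C=CCBr
Why: Williamson etherification that again should spare the one phenol chelated to the acetyl group; both ring carbons are now substituted, so these ethers cannot rearrange later.

Step 4
Reactants: 6 2,4-dihydroxybenzoic acid; 2 allyl bromide
Product: 8 2,4-bis(allyloxy)benzoic acid, via allyl 2,4-bis(allyloxy)benzoate 7 (not isolated)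
Conditions: allyl bromide (3.5 equiv), K2CO3, DMF, 60 °C; then NaOH, MeOH–H2O, 70 °C; HCl work-up
Reagents that add atoms: allyl bromide, C=CCBr; sodium hydroxide, [Na+].[OH-]
Why: Exhaustive O-alkylation followed by saponification of the allyl ester in the same flask (acyl–oxygen cleavage), the aryl allyl ethers being inert to hydroxide.

Step 5
Reactants: 8 2,4-bis(allyloxy)benzoic acid; 5 1-[3,5-diallyl-2-hydroxy-4,6-bis(allyloxy)phenyl]ethanone
Product: 10 1-[3,5-diallyl-2-hydroxy-4,6-bis(allyloxy)phenyl]-3-[2,4-bis(allyloxy)phenyl]propane-1,3-dione, via 2,4-bis(allyloxy)benzoyl chloride 9 (not isolated)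
Conditions: 8, (COCl)2, DMF (cat.), CH2Cl2, 0 °C to rt, evaporate; 5, LiN(SiMe3)2 (3.2 equiv), THF, −78 °C, then 9, −78 °C to rt; aq NH4Cl
Reagents that add atoms: none
Why: Claisen-type C-acylation of the lithium enolate–phenoxide dianion of a 2-hydroxyacetophenone with an aroyl chloride (the one-flask form of the Baker–Venkataraman route to 2-hydroxyaryl 1,3-diketones), the third equivalent of base taking up the acidic diketone as it forms and so preventing double acylation.

Step 6
Reactants: 10 1-[3,5-diallyl-2-hydroxy-4,6-bis(allyloxy)phenyl]-3-[2,4-bis(allyloxy)phenyl]propane-1,3-dione; 11 prenyl bromide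
Product: 12 1-[3,5-diallyl-2-hydroxy-4,6-bis(allyloxy)phenyl]-3-[2,4-bis(allyloxy)phenyl]-2-prenylpropane-1,3-dione (racemic at C2)
Conditions: prenyl bromide (1.1 equiv), K2CO3 (1.2 equiv), acetone, rt
Reagents that add atoms: prenyl bromide, CC(C)=CCBr
Why: C-alkylation of a 1,3-diketone, whose doubly stabilised enolate is more acidic than the chelated, flanked ring-A phenol and should attack the primary allylic carbon of the bromide (SN2); the new C2 centre forms as a racemate and disappears in step 7.

Step 7
Reactants: 12 1-[3,5-diallyl-2-hydroxy-4,6-bis(allyloxy)phenyl]-3-[2,4-bis(allyloxy)phenyl]-2-prenylpropane-1,3-dione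
Product: 13 6,8-diallyl-5,7-bis(allyloxy)-2-[2,4-bis(allyloxy)phenyl]-3-prenyl-4H-chromen-4-one
Conditions: NaOAc, AcOH, 100 °C
Reagents that add atoms: none
Why: Cyclodehydration of a 2-hydroxyaryl 1,3-diketone to a flavone (ring C), the ring-A phenol adding to the ring-B ketone and the hemiketal losing water, in buffered acetic acid that should leave the prenyl alkene and the allyl ethers untouched.

Step 8
Reactants: 13 6,8-diallyl-5,7-bis(allyloxy)-2-[2,4-bis(allyloxy)phenyl]-3-prenyl-4H-chromen-4-one
Product: 14 6,8-diallyl-5,7-bis(allyloxy)-2-[2,4-bis(allyloxy)phenyl]-3-{[(2S)-3,3-dimethyloxiran-2-yl]methyl}-4H-chromen-4-one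
Conditions: 1,2:4,5-di-O-isopropylidene-β-L-erythro-2,3-hexodiulo-2,6-pyranose (enantiomer of the Shi ketone, 0.3 equiv), KHSO5 (as 2KHSO5·KHSO4·K2SO4, 1.4 equiv), K2CO3, Bu4NHSO4 (cat.), MeCN–CH2(OMe)2 (1:2), aq Na2B4O7/Na2H2EDTA buffer, pH about 10.5, 0 °C
Reagents that add atoms: potassium peroxymonosulfate, [K+].[O-]S(=O)(=O)OO
Why: Shi asymmetric epoxidation, in which the chiral dioxirane should pick the only trisubstituted alkene over the six monosubstituted ones and deliver oxygen through the spiro transition state to the face that gives the (S)-epoxide (the D-fructose ketone gives R with 2-methylalk-2-enes, so its enantiomer is used).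

Step 9
Reactants: 14 6,8-diallyl-5,7-bis(allyloxy)-2-[2,4-bis(allyloxy)phenyl]-3-{[(2S)-3,3-dimethyloxiran-2-yl]methyl}-4H-chromen-4-one
Product: 16 (R)-6,8-diallyl-5,7,4'-trihydroxyflavone bridged from C3 to O2' by CH2–CH[C(CH3)2OH] (diallyl oxepinoflavone), via tetraphenol epoxide 15 (not isolated)
Conditions: Pd(PPh3)4 (8 mol %), K2CO3 (6 equiv), MeOH–THF (3:1), rt then 50 °C; aq NH4Cl
Reagents that add atoms: none
Why: Zerovalent palladium ionises the four aryl allyl ethers to π-allylpalladium cations and phenoxides, methoxide removes the allyl groups as allyl methyl ether, and the ring-B 2'-phenoxide of 15 then attacks the secondary epoxide carbon from the side opposite to its C–O bond, the event proposed for the biosynthesis from a 3-(epoxyprenyl)-2'-hydroxyflavone. The closest known reaction type is the base- or fluoride-triggered phenoxide opening of enantioenriched prenyl epoxides that gives 2-(2-hydroxypropan-2-yl)dihydrobenzofurans, here preceded by a Tsuji–Trost-type deallylation. Ring D closes in the 7-exo-tet mode, helped by the fact that four of its seven atoms (C2', C1', C2, C3) are sp2 carbons of ring B and ring C that hold O2' and the epoxide within reach. The new stereocentre arises by SN2 inversion at the (S)-epoxide carbon and should therefore be R, its configuration being fixed by the epoxide from step 8, while the epoxide oxygen becomes the tertiary alcohol. The step needs 7-exo attack at the secondary carbon over 8-endo attack at the tertiary carbon, which basic SN2 conditions secure, and attack by O2' alone, which geometry secures because the 5-, 7- and 4'-phenoxides cannot reach the epoxide. The C-allyl groups carry no leaving group and should pass unchanged.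

Step 10
Reactants: 16 (R)-diallyl oxepinoflavone; 17 2-methylbut-2-ene
Product: 18 CNP0328977.2, the (R)-6,8-diprenyl oxepinoflavone
Conditions: second-generation Grubbs catalyst RuCl2(=CHPh)(PCy3)(SIMes) (10 mol %), 2-methylbut-2-ene–CH2Cl2 (1:1), 40 °C, sealed tube
Reagents that add atoms: 2-methylbut-2-ene, CC=C(C)C
Why: Olefin cross-metathesis of the two allylarene termini with excess 2-methylbut-2-ene should exchange each =CH2 for =C(CH3)2 with loss of propene, a standard allyl-to-prenyl conversion that tolerates free phenols and the tertiary alcohol and does not touch the stereocentre.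

**Compound list**

1 | 2,4,6-trihydroxyacetophenone | CC(=O)c1c(O)cc(O)cc1O | starting material
2 | allyl bromide (3-bromoprop-1-ene) | C=CCBr | starting material
3 | 1-[2-hydroxy-4,6-bis(allyloxy)phenyl]ethanone | CC(=O)c1c(O)cc(OCC=C)cc1OCC=C | intermediate
4 | 1-(3,5-diallyl-2,4,6-trihydroxyphenyl)ethanone | CC(=O)c1c(O)c(CC=C)c(O)c(CC=C)c1O | intermediate
5 | 1-[3,5-diallyl-2-hydroxy-4,6-bis(allyloxy)phenyl]ethanone | CC(=O)c1c(O)c(CC=C)c(OCC=C)c(CC=C)c1OCC=C | intermediate
6 | 2,4-dihydroxybenzoic acid | O=C(O)c1ccc(O)cc1O | starting material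
7 | allyl 2,4-bis(allyloxy)benzoate (not isolated) | C=CCOC(=O)c1ccc(OCC=C)cc1OCC=C | intermediate
8 | 2,4-bis(allyloxy)benzoic acid | O=C(O)c1ccc(OCC=C)cc1OCC=C | intermediate
9 | 2,4-bis(allyloxy)benzoyl chloride (not isolated) | O=C(Cl)c1ccc(OCC=C)cc1OCC=C | intermediate
10 | 1-[3,5-diallyl-2-hydroxy-4,6-bis(allyloxy)phenyl]-3-[2,4-bis(allyloxy)phenyl]propane-1,3-dione | O=C(CC(=O)c1ccc(OCC=C)cc1OCC=C)c1c(O)c(CC=C)c(OCC=C)c(CC=C)c1OCC=C | intermediate
11 | prenyl bromide (1-bromo-3-methylbut-2-ene) | CC(C)=CCBr | starting material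
12 | 1-[3,5-diallyl-2-hydroxy-4,6-bis(allyloxy)phenyl]-3-[2,4-bis(allyloxy)phenyl]-2-prenylpropane-1,3-dione, racemic at C2 | O=C(C(CC=C(C)C)C(=O)c1ccc(OCC=C)cc1OCC=C)c1c(O)c(CC=C)c(OCC=C)c(CC=C)c1OCC=C | intermediate
13 | 6,8-diallyl-5,7-bis(allyloxy)-2-[2,4-bis(allyloxy)phenyl]-3-prenyl-4H-chromen-4-one | C=CCOc1ccc(-c2oc3c(CC=C)c(OCC=C)c(CC=C)c(OCC=C)c3c(=O)c2CC=C(C)C)c(OCC=C)c1 | intermediate
14 | 6,8-diallyl-5,7-bis(allyloxy)-2-[2,4-bis(allyloxy)phenyl]-3-{[(2S)-3,3-dimethyloxiran-2-yl]methyl}-4H-chromen-4-one | C=CCOc1ccc(-c2oc3c(CC=C)c(OCC=C)c(CC=C)c(OCC=C)c3c(=O)c2C[C@@H]2OC2(C)C)c(OCC=C)c1 | intermediate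
15 | 6,8-diallyl-2-(2,4-dihydroxyphenyl)-3-{[(2S)-3,3-dimethyloxiran-2-yl]methyl}-5,7-dihydroxy-4H-chromen-4-one, present as its phenoxides (not isolated) | C=CCc1c(O)c(CC=C)c2oc(-c3ccc(O)cc3O)c(C[C@@H]3OC3(C)C)c(=O)c2c1O | intermediate
16 | 6,8-diallyl-5,7,4'-trihydroxyflavone in which C3 is joined through CH2–CH[C(CH3)2OH]–O to C2' (oxepine ring D), carbinol-bearing CH of R configuration | C=CCc1c(O)c(CC=C)c2oc3c(c(=O)c2c1O)C[C@H](C(C)(C)O)Oc1cc(O)ccc1-3 | intermediate
17 | 2-methylbut-2-ene | CC=C(C)C | starting material
18 | CNP0328977.2: 5,7,4'-trihydroxy-6,8-diprenylflavone in which C3 is joined through CH2–CH[C(CH3)2OH]–O to C2' (oxepine ring D), carbinol-bearing CH of R configuration | CC(C)=CCc1c(O)c(CC=C(C)C)c2oc3c(c(=O)c2c1O)C[C@H](C(C)(C)O)Oc1cc(O)ccc1-3 | target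

**Count and risks**

Total step count: 10. Longest linear sequence: 9 steps (1, 2, 3, 5, 6, 7, 8, 9, 10); step 4 is a one-step side branch.

Steps most likely to fail:

1. Step 9. The ring closure may lag behind ether cleavage, so that methanol or methoxide opens the epoxide. Palladium hydride may also move the C-allyl double bonds into conjugation with ring A. The fallback takes palladium and methanol out of the ring-closing event. It sets out from 13 and returns at 16. The allyl ethers of 13 are cleaved first with Pd(PPh3)4 and morpholine in THF to give the tetraphenol 6,8-diallyl-2-(2,4-dihydroxyphenyl)-5,7-dihydroxy-3-prenyl-4H-chromen-4-one F1. Silylation with tert-butyldimethylsilyl triflate and 2,6-lutidine gives the tetrakis(tert-butyldimethylsilyl) ether of that flavone F2. Epoxidation under the conditions of step 8 gives the (S)-epoxide of the tetrakis(silyl) ether F3. Bu4NF in THF at 0 °C to rt then frees the phenoxides (15 in the flask), which should close ring D to give 16.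

2. Step 8. Facial selectivity of oxygen transfer may be poor at a prenyl group that sits next to the bulky 2-aryl ring. The fallback replaces asymmetric catalysis by resolution. It sets out from 13 and returns at 16. mCPBA with NaHCO3 in CH2Cl2 at 0 °C should epoxidise only the trisubstituted alkene to give the racemic 3-[(3,3-dimethyloxiran-2-yl)methyl] hexaallyl flavone F4. The conditions of step 9 then give the racemic diallyl oxepinoflavone F5. Preparative chromatography on a chiral stationary phase (amylose tris(3,5-dimethylphenylcarbamate)) separates the enantiomers and delivers 16.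

3. Step 6. O-alkylation of the diketone enolate or of the ring-A phenol, and double alkylation, may compete with clean C-monoalkylation. The fallback installs the prenyl group on the finished flavone. It sets out from 10 and returns at 13. Cyclodehydration of 10 (NaOAc, AcOH, 100 °C) gives 6,8-diallyl-5,7-bis(allyloxy)-2-[2,4-bis(allyloxy)phenyl]-4H-chromen-4-one F6. Lithiation at C3 with LiN(iPr)2 in THF at −78 °C and quenching with I2 gives the 3-iodo derivative of that flavone F7. Stille coupling of F7 with tributyl(3-methylbut-2-en-1-yl)stannane and Pd(PPh3)4 in DMF at 80 °C should give 13.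

Further compounds
F1 | step 9 | 6,8-diallyl-2-(2,4-dihydroxyphenyl)-5,7-dihydroxy-3-prenyl-4H-chromen-4-one | C=CCc1c(O)c(CC=C)c2oc(-c3ccc(O)cc3O)c(CC=C(C)C)c(=O)c2c1O
F2 | step 9 | 6,8-diallyl-5,7-bis(tert-butyldimethylsilyloxy)-2-[2,4-bis(tert-butyldimethylsilyloxy)phenyl]-3-prenyl-4H-chromen-4-one | C=CCc1c(O[Si](C)(C)C(C)(C)C)c(CC=C)c2oc(-c3ccc(O[Si](C)(C)C(C)(C)C)cc3O[Si](C)(C)C(C)(C)C)c(CC=C(C)C)c(=O)c2c1O[Si](C)(C)C(C)(C)C
F3 | step 9 | 6,8-diallyl-5,7-bis(tert-butyldimethylsilyloxy)-2-[2,4-bis(tert-butyldimethylsilyloxy)phenyl]-3-{[(2S)-3,3-dimethyloxiran-2-yl]methyl}-4H-chromen-4-one | C=CCc1c(O[Si](C)(C)C(C)(C)C)c(CC=C)c2oc(-c3ccc(O[Si](C)(C)C(C)(C)C)cc3O[Si](C)(C)C(C)(C)C)c(C[C@@H]3OC3(C)C)c(=O)c2c1O[Si](C)(C)C(C)(C)C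
F4 | step 8 | racemic 6,8-diallyl-5,7-bis(allyloxy)-2-[2,4-bis(allyloxy)phenyl]-3-[(3,3-dimethyloxiran-2-yl)methyl]-4H-chromen-4-one | C=CCOc1ccc(-c2oc3c(CC=C)c(OCC=C)c(CC=C)c(OCC=C)c3c(=O)c2CC2OC2(C)C)c(OCC=C)c1
F5 | step 8 | racemic diallyl oxepinoflavone (racemate of 16) | C=CCc1c(O)c(CC=C)c2oc3c(c(=O)c2c1O)CC(C(C)(C)O)Oc1cc(O)ccc1-3
F6 | step 6 | 6,8-diallyl-5,7-bis(allyloxy)-2-[2,4-bis(allyloxy)phenyl]-4H-chromen-4-one | C=CCOc1ccc(-c2cc(=O)c3c(OCC=C)c(CC=C)c(OCC=C)c(CC=C)c3o2)c(OCC=C)c1
F7 | step 6 | 6,8-diallyl-5,7-bis(allyloxy)-2-[2,4-bis(allyloxy)phenyl]-3-iodo-4H-chromen-4-one | C=CCOc1ccc(-c2oc3c(CC=C)c(OCC=C)c(CC=C)c(OCC=C)c3c(=O)c2I)c(OCC=C)c1
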